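I read each flask at 1.0 h. The flasks differ in their charge of starting material, the limiting reagent, while the enzyme stays at 0.021 mol% and the second substrate at 4.00 equiv.

the same everywhere: free enzyme 0.021 mol%

| charge | starting material | second substrate | remark | time |
|---|---|---|---|---|
| epsilon | 11 mM | 4 equiv | run made earlier |  |
| theta | 28 mM | 4 equiv | run made earlier |  |
| beta | 49 mM | 4 equiv | run made earlier |  |
| south-east | 12 mM | 4.00 equiv |  | 1.0 h |
| east | 15 mM | 4.00 equiv |  | 1.0 h |
| west | 25 mM | 4.00 equiv |  | 1.0 h |
| south-west | 40 mM | 4.00 equiv |  | 1.0 h |
| south | 60 mM | 4.00 equiv |  | 1.0 h |

- epsilon (time / min: target / %, starting material / %): 4.00: 5, 101; 10.0: 0, 97; 20.0: 3, 97; 30.0: 4, 97; 40.0: 9, 89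
- theta (time / min: target / %, starting material / %): 3.00: 3, 98; 6.00: 1, 95; 12.0: 8, 97; 20.0: 6, 91; 40.0: 15, 86
- beta (time / min: target / %, starting material / %): 3.00: 3, 99; 6.00: 5, 99; 12.0: 5, 95; 20.0: 13, 89; 40.0: 21, 81

(readings scatter by 2 percentage points)

- "hardly changes" means that all values lie within two and a half points (for a concentration: within two and a half percent of the largest)

- amount of target at the end, in percent of the starting material charged for south-east, east, west, south-west, south, in this order
- how that number moves from the first to the last of them (rises, then falls / rises all the way / hardly changes / falls, then rises / falls all the way)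

In the beta run at 40.0 min, target stands at 21 % of the charge, and dividing that fraction by the enzyme's fraction 0.021 mol% and by the time gives 25.0 /min. This number is the mean turnover rate, the turnover frequency: target found per enzyme charged per minute, averaged from the start to the reading. By the same reckoning, epsilon reads 10.7 /min and theta 17.9 /min, so from epsilon to beta the charge grows 4.45-fold and the rate 2.34-fold, each reading carrying a scatter of 2 percentage points.

I draw the curve of each flask as a straight line from the origin, with slope equal to the turnover rate times the loading. Beta's line reaches the full charge at 190 min, and the hour is a third of that, so I put no level inside the hour. Holding the nearest run's rate for 1.0 h gives me 13.5 % for south-east and 31.5 % for south, whose charge exceeds beta's.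

The forecast is lower than my line at south: it gives 12 %, 15 %, 20 %, 25 % and 30 %, a row that rises all the way, saying “There is no sign of inhibition up to 49 mM, so I expect a steady rise.”

The flasks give 13.4 %, 15.3 %, 19.6 %, 23.0 % and 24.9 %, a row that rises all the way.

    starting material + free enzyme ⇌ first complex (K = 84.9 /M, k = 5190 /M/s)
    first complex ⇌ loaded enzyme + first product (K = 0.0200 M, k = 1.37 /s)
    second substrate + loaded enzyme ⇌ second complex (K = 6.80 /M, k = 708 /M/s)
    second complex → free enzyme + target (k = 1.09 /s)
    target + first product → side product (k = 0.00599 /M/s)

South ends below the forecast and below my line, with a mean turnover rate of 19.8 /min over the hour, against the 25.0 /min read in beta at 40.0 min. At the end of south, 3.12 % of the charge stands as side product beside the 24.9 % of target. South-east averages 10.6 /min over the hour, against the 10.7 /min read in epsilon at 40.0 min.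

(The readings stem from a simulated flask for substances that don't exist, noise included.)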